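# Proposed synthesis of CNP0141816.1, (7R,8S,7'S,8'R)-8-hydroxy furofuran lignan with a C7 guaiacyl and a C7' veratryl group

## Analysis of the target

The target is a furofuran lignan, a cis-fused 2,6-diaryl-3,7-dioxabicyclo[3.3.0]octane, with a tertiary hydroxyl group at the ring-fusion carbon C8. In the lignan numbering used throughout, ring A is C7–O–C9'–C8'–C8 and carries the 4-hydroxy-3-methoxyphenyl (guaiacyl) group at C7; ring B is C7'–O–C9–C8–C8' and carries the 3,4-dimethoxyphenyl (veratryl) group at C7'. The four stereocentres are contiguous (7R, 8S, 7'S, 8'R): C8–OH and C8'–H lie on the same face, and both aryl groups are exo, the guaiacyl group cis to C8–OH on ring A and the veratryl group cis to C8'–H on ring B. Because the two aryl groups differ, the skeleton cannot be made by dimerising one C6–C3 unit. Both C7–O and C7'–O are benzylic ethers of electron-rich arenes: acid ionises them (epimerisation) and hydrogenolysis can cleave them. The free phenol para to C7 opens a quinone methide pathway under base, so it stays masked until the last step. The difficulty is the fully substituted, oxygen-bearing C8, which is flanked by three stereocentres and must be formed with control of relative and absolute configuration. The strategy reads ring B as a three-atom unit C9–O–C7', a carbonyl ylide built from veratraldehyde and one methylene group. This ylide is added across a C8=C8' double bond that belongs to a ring A butenolide, in which C7 is the only stereocentre and a boryl group on C8 stands in for the hydroxyl.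

## Retrosynthetic reasoning

**19 to 18.** The phenol is unmasked last. Target 19 is traced back to its benzyl ether 18. A benzyl ether is inert to alkylzinc reagents, copper boryl species, aqueous acid, fluoride, perborate and hydride, which are all met on the way. The forward step must cleave the aryl–O–benzyl bond without touching the two cyclic benzylic ethers.

**18 to 16 (through 17).** Ring A is opened at the C9'–O bond, not at C7–O. This gives triol 16, in which C9' is a primary alcohol and C7 keeps its oxygen. Forward, the primary hydroxyl is sulfonylated (tosylate 17) and displaced by the C7 hydroxyl, so the C7–O bond is never broken and C7 cannot epimerise. Cutting at C7–O would mean a benzylic cation and thermodynamic control only.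

**16 to 15.** C9' is taken back to the carboxyl level, which gives hydroxy lactone 15. The lactone carbonyl is the group that makes a C8=C8' alkene electron-poor further back, so this oxidation level is a requirement of the key step. Forward, one hydride reduction suffices.

**15 to 14.** The C8–O bond is exchanged for a C8–B bond (boryl lactone 14). An oxygen substituent on C8 of the alkene would make it a vinylogous carbonate, too electron-rich for a nucleophilic ylide. A pinacolboryl group has an empty p orbital, is no donor, and is oxidised to the alcohol with retention. Forward, the oxidation must spare the lactone and the new β-hydroxy carbonyl unit.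

**14 to 8 and 12 (through 13).** This is the key disconnection. C8–C9 and C7'–C8' are cut, so ring B falls apart into carbonyl ylide 13 and boryl butenolide 8. The cut is made here because one convergent step then forms two C–C bonds, ring B and three stereocentres (C8, C8', C7'), all relayed from C7. The ylide is released from α-chloro silylmethyl ether 12. The forward reaction must join the CH2 end of the ylide to C8, add anti to the C7 aryl group, place the veratryl group exo, and leave the acidic C7–H untouched.

**8 to 6 (through 7), and 6 to 4 and 5.** The lactone C–O bond is cut to the (Z)-β-boryl-γ-hydroxy enoate 7, which is held as its silyl ether 6. Removing boron and hydrogen from the alkene of 6 gives ynoate 4 and diboron 5. Syn addition of boron and hydrogen to the ynoate gives exactly the Z geometry that lets the C7 oxygen reach the ester. The silyl ether ensures that the butenolide, whose C7–H is acidic, is formed only under acid.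

**4 to 3, and 3 to 1 and 2.** The silyl ether 4 comes from carbinol 3, and the C7–alkyne bond of 3 is cut to aldehyde 1 and methyl propiolate 2. The forward step is a catalytic asymmetric alkynylation that sets C7, the stereocentre from which all others are derived.

**12 to 11, and 11 to 9 and 10.** Chloro ether 12 comes from acetal 11 by exchange of one alkoxy group for chloride. Acetal 11 comes from veratraldehyde 9 and (trimethylsilyl)methanol 10. Compound 12 is racemic, which is of no consequence because its carbon becomes planar in the ylide.

## Alternatives that were turned down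

**Alternative 1:** aryl ketene cycloaddition, then Baeyer–Villiger ring expansion.
- Disconnection: C7–C8 and C8'–C9' are cut, so that ring A shrinks to a cyclobutanone fused to ring B.
- Forward key step: the aryl ketene A3, made in the flask from the arylacetyl chloride and a tertiary amine, adds in a [2+2] sense to the ring B silyl enol ether A2. The nucleophilic C8' bonds to the ketene carbonyl carbon and the oxygenated C8 to the aryl-bearing carbon, giving silyloxy cyclobutanone A1. Baeyer–Villiger oxidation then moves the benzylic C7 onto oxygen and gives lactone A4, the silyl ether counterpart of 15.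
- For it: oxygen sits on C8 from the start, so no placeholder and no oxidation of a C–B bond are needed. The polarity of the partners is matched, whereas the chosen route must bring a nucleophilic ylide onto a fully substituted β-carbon. Both reactions are long established, so on novelty of the key step this alternative is the stronger one.
- Against it:
  - A mono-aryl ketene with a donor-substituted ring is a weak electrophile and dimerises readily; enol ethers of this kind normally need halogenated ketenes or a stoichiometric Lewis acid.
  - A2 must be formed by enolising a tetrahydrofuran-3-one towards C8' and not towards the α-alkoxy carbon C9.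
  - Thermal ketene additions tend to place the larger ketene substituent on the concave face, so the exo aryl would have to be reached by epimerising C7 next to the ketone.
  - A1 is a strained β-silyloxy ketone that can open by retro-aldol cleavage on slight desilylation.
  - The peracid has to spare two electron-rich arenes.
- Comparison: the step count is about the same. The chosen strategy offers instead a union of two aldehyde-derived halves with no regiochemical question in enol ether formation, no strained intermediate and no peracid.

**Alternative 2:** rhodium-catalysed arylative cyclisation of an alkynyl ketone.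
- Disconnection: C8–C8' and the C7'–aryl bond.
- Forward key step: alkynyl ketone A6 (the propargyl ether of an α-hydroxy ketone) reacts with boronic acid A7 under rhodium catalysis. The arylrhodium species adds syn across the terminal alkyne with the aryl group going to C7', and the alkenylrhodium at C8' adds to the C8 ketone. This gives A5, with ring A, the tertiary alcohol and an exocyclic veratrylidene group.
- For it: the step is catalytic and convergent, the reaction class is well described for alkyne-tethered ketones, and the veratryl group arrives as a shelf-stable boronic acid instead of a labile chloro ether. On reliability of the key step itself this alternative is the stronger one.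
- Against it:
  - A5 is still one ring and two stereocentres (C8', C7') short. Ring B must be closed by adding C9–OH across the styrene-type C7'=C8' bond, a 5-endo closure that runs through a benzylic cation at C7' beside a tertiary allylic alcohol, which can ionise or transpose under the same acid.
  - A6 is an α-aryl α-alkoxy ketone whose C7–H is more acidic than that of 8, and it is exposed to the basic aqueous medium of the rhodium step.
  - Terminal alkynes divert arylrhodium species into alkynyl complexes and oligomers.
  - The facial preference of the ketone addition relative to C7 is not obviously biased.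
- Comparison: more steps follow the key step (ring B closure, two desilylations). The chosen strategy offers instead the setting of C8, C8' and C7' in one concerted event, with no late cation chemistry.

**Alternative 3:** α-ketol shift with ring contraction of a tetrahydropyranone.
- Disconnection: the C8–C8' bond is taken back to a C7–C8' bond, so ring B is enlarged by C7 to the 4-aryl-4-hydroxytetrahydropyran-3-one A9.
- Forward key step: with an alkoxide base or an aluminium alkoxide, C8' migrates from the carbinol carbon C7 to the ketone carbon C8. This gives hydroxy ketone A8, which has ring B and C8–OH and an aroyl group on C8. Reduction of the aryl ketone and closure of ring A would follow.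
- For it: all oxygen atoms are in place, the key step is a redox-neutral isomerisation with no organometallic reagent, and the configuration of C8 is tied to C8' by the intramolecular shift. In atom economy of the key step it is stronger than the chosen route.
- Against it:
  - Equilibria of this type normally favour the six-membered hydroxy ketone over the acyl-substituted five-membered carbinol, so only the conjugation of the new aryl ketone would drive the contraction.
  - The electron-rich aryl group on C7 competes as the migrating group. When the hydroxyl is held in the carbonyl plane by the metal, it is the axial aryl group, not the ring bond, that is aligned with the carbonyl π* orbital.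
  - A9 holds three stereocentres, one of them a tertiary benzylic alcohol, and is no easier to make than the target.
  - C7 must be set after the key step by a diastereoselective reduction.
- Comparison: this is the longest of the four routes. The chosen strategy offers instead a short precursor synthesis and relay of all stereocentres from one catalytically set centre.

Key step: step 7

Assumption: (S,S)-ProPhenol is taken to be the ligand antipode that delivers the (R)-carbinol 3 from aldehyde 1; the mirror-image ligand is equally available and is used if the sense of induction is the opposite.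

## Steps

Step 1
Reactants: 1 4-(benzyloxy)-3-methoxybenzaldehyde (O-benzylvanillin); 2 methyl propiolate
Product: 3 methyl (4R)-4-[4-(benzyloxy)-3-methoxyphenyl]-4-hydroxybut-2-ynoate
Conditions: Me2Zn (3 equiv), (S,S)-ProPhenol (20 mol%), Ph3P=O (40 mol%), toluene, 0–4 °C; aq NH4Cl
Reagents that add atoms: none
Why: Zinc–ProPhenol catalysed enantioselective alkynylation of an aromatic aldehyde: Me2Zn zincates the propiolate C–H and the dinuclear zinc alkoxide catalyst delivers the alkynyl group to one face of the carbonyl group, which sets C7; the benzyl ether and the ester do not react with the alkylzinc at this temperature.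

Step 2
Reactants: 3 methyl (4R)-4-[4-(benzyloxy)-3-methoxyphenyl]-4-hydroxybut-2-ynoate
Product: 4 methyl (4R)-4-[4-(benzyloxy)-3-methoxyphenyl]-4-[(triethylsilyl)oxy]but-2-ynoate
Conditions: Et3SiOTf (1.2 equiv), 2,6-lutidine (2 equiv), CH2Cl2, −78 °C
Reagents that add atoms: triethylsilyl trifluoromethanesulfonate, CC[Si](CC)(CC)OS(=O)(=O)C(F)(F)F
Why: O-Silylation with a silyl triflate and a hindered pyridine base is fast at low temperature, so the base-sensitive γ-hydroxy ynoate has no time to isomerise; the silyl ether keeps the hydroxyl from lactonising in the basic medium of step 3.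

Step 3
Reactants: 4 methyl (4R)-4-[4-(benzyloxy)-3-methoxyphenyl]-4-[(triethylsilyl)oxy]but-2-ynoate; 5 bis(pinacolato)diboron
Product: 6 methyl (2Z,4S)-4-[4-(benzyloxy)-3-methoxyphenyl]-3-(4,4,5,5-tetramethyl-1,3,2-dioxaborolan-2-yl)-4-[(triethylsilyl)oxy]but-2-enoate
Conditions: CuCl (5 mol%), Xantphos (5 mol%), NaOtBu (10 mol%), MeOH (2 equiv), THF, 0 °C → rt
Reagents that add atoms: none
Why: Copper-catalysed β-borylation of an ynoate (borylcupration, then protonation): the copper boryl species adds syn with boron on the β-carbon and MeOH protonates the α-alkenylcopper, so the silyloxy-bearing carbon ends up cis to the ester (Z); C7 is not touched, and its descriptor changes from R to S only because the boryl-substituted carbon ranks below the aryl group.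

Step 4
Reactants: 6 methyl (2Z,4S)-4-[4-(benzyloxy)-3-methoxyphenyl]-3-(4,4,5,5-tetramethyl-1,3,2-dioxaborolan-2-yl)-4-[(triethylsilyl)oxy]but-2-enoate
Product: 8 (5S)-5-[4-(benzyloxy)-3-methoxyphenyl]-4-(4,4,5,5-tetramethyl-1,3,2-dioxaborolan-2-yl)furan-2(5H)-one, via hydroxy enoate 7 (not isolated)
Conditions: AcOH/THF/H2O (3:1:1), rt → 40 °C
Reagents that add atoms: none
Why: Acidic desilylation followed by lactonisation (intramolecular transesterification) of the (Z)-γ-hydroxy enoate with loss of methanol; the C7–O bond is not broken, so the configuration is kept, and acid is used instead of fluoride or alkoxide because C7–H of the butenolide is acidic (γ-deprotonation would give a 2-oxyfuran).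

Step 5
Reactants: 9 3,4-dimethoxybenzaldehyde (veratraldehyde); 10 (trimethylsilyl)methanol (2.5 equiv)
Product: 11 4-{bis[(trimethylsilyl)methoxy]methyl}-1,2-dimethoxybenzene
Conditions: TsOH·H2O (1 mol%), cyclohexane, reflux with azeotropic removal of water; then Et3N
Reagents that add atoms: none
Why: Acid-catalysed acetalisation driven by removal of water; the α-silyl alcohol is stable to catalytic sulfonic acid and the excess is recovered by distillation.

Step 6
Reactants: 11 4-{bis[(trimethylsilyl)methoxy]methyl}-1,2-dimethoxybenzene
Product: 12 racemic chloro(3,4-dimethoxyphenyl)methyl (trimethylsilyl)methyl ether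
Conditions: AcCl (1.1 equiv), SOCl2 (2 mol%), CH2Cl2, 0 °C → rt; volatiles removed in vacuo; used at once
Reagents that add atoms: acetyl chloride, CC(Cl)=O
Why: Exchange of an acetal alkoxy group for chloride: O-acylation and loss of (trimethylsilyl)methyl acetate give the veratryl-stabilised oxocarbenium ion, which chloride captures; the product is moisture-sensitive and is not purified.

Step 7
Reactants: 8 (5S)-5-[4-(benzyloxy)-3-methoxyphenyl]-4-(4,4,5,5-tetramethyl-1,3,2-dioxaborolan-2-yl)furan-2(5H)-one; 12 racemic chloro(3,4-dimethoxyphenyl)methyl (trimethylsilyl)methyl ether (3 equiv)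
Product: 14 (3S,3aR,6S,6aS)-3-[4-(benzyloxy)-3-methoxyphenyl]-6-(3,4-dimethoxyphenyl)-3a-(4,4,5,5-tetramethyl-1,3,2-dioxaborolan-2-yl)tetrahydro-1H,3H-furo[3,4-c]furan-1-one, via carbonyl ylide 13 (not isolated)
Conditions: CsF (4 equiv, dried, added in portions to 8 + 12), MeCN, 0 °C → rt
Reagents that add atoms: none
Why: Proposed new method: chloride ionises from 12 to give the veratryl-stabilised oxocarbenium ion, fluoride removes the silyl group from the neighbouring CH2, and the resulting E-configured carbonyl ylide 13 adds in a concerted, suprafacial [3+2] manner across C8=C8' of 8; the closest known reaction type is the fluoride-induced 1,3-elimination of α-chloro silylmethyl ethers with cycloaddition of the non-stabilised ylides to acrylates, enones and maleates, whereas an alkenylboronate that is also a β,β-disubstituted enoate has not been used as the partner. Ring B closes by intermolecular [π4s+π2s] cycloaddition; both new bonds (C8–C9 and C7'–C8') form on one face of the alkene, so the ring fusion can only be cis. Regiochemistry: the ylide carries its nucleophilic character at the unsubstituted CH2 end (the electron-rich aryl group holds the positive charge at C7'), and this small terminus attacks the β-carbon C8 of the enoate, which is also the hindered position; the empty p orbital on boron lowers the LUMO without reversing the polarisation set by the lactone carbonyl. C8 and C8' take their absolute configuration from attack on the face anti to the aryl group at C7, the only stereocentre of 8, which places boron cis to that aryl group. C7' is set by an exo transition state in which the ylide oxygen and the aryl group of the E-ylide point away from the lactone carbonyl, so that the veratryl group ends up cis to C8'–H; the endo arrangement would push the aryl group under the lactone C=O. The step also needs C7–H (benzylic and γ to the lactone carbonyl) to stay in place: CsF is almost insoluble in MeCN and is dosed into a solution holding 12 in excess, so that dissolved fluoride is consumed at silicon, and the mixture is kept cold and anhydrous to limit fluoride binding to boron.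

Step 8
Reactants: 14 (3S,3aR,6S,6aS)-3-[4-(benzyloxy)-3-methoxyphenyl]-6-(3,4-dimethoxyphenyl)-3a-(4,4,5,5-tetramethyl-1,3,2-dioxaborolan-2-yl)tetrahydro-1H,3H-furo[3,4-c]furan-1-one
Product: 15 (3R,3aS,6S,6aR)-3-[4-(benzyloxy)-3-methoxyphenyl]-6-(3,4-dimethoxyphenyl)-3a-hydroxytetrahydro-1H,3H-furo[3,4-c]furan-1-one
Conditions: NaBO3·4H2O (5 equiv), THF/H2O (1:1), rt
Reagents that add atoms: sodium perborate (peroxoborate dimer, hydrate water omitted), [Na+].[Na+].O[B-]1(O)OO[B-](O)(O)OO1
Why: Oxidation of a tertiary alkylboronate: peroxide adds to boron and C8 migrates from boron to oxygen with retention, then the borate is hydrolysed; the near-neutral perborate medium should spare the lactone and the new β-hydroxy carbonyl unit.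

Step 9
Reactants: 15 (3R,3aS,6S,6aR)-3-[4-(benzyloxy)-3-methoxyphenyl]-6-(3,4-dimethoxyphenyl)-3a-hydroxytetrahydro-1H,3H-furo[3,4-c]furan-1-one
Product: 16 (3S,4R,5S)-3-{(R)-[4-(benzyloxy)-3-methoxyphenyl](hydroxy)methyl}-5-(3,4-dimethoxyphenyl)-4-(hydroxymethyl)tetrahydrofuran-3-ol
Conditions: LiAlH4 (3 equiv), THF, 0 °C → rt; aq potassium sodium tartrate
Reagents that add atoms: none
Why: Hydride reduction of the lactone to the 1,4-diol; no stereocentre is involved, ring B and the benzyl ether are inert, and the tertiary alcohol is carried as its alkoxide.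

Step 10
Reactants: 16 (3S,4R,5S)-3-{(R)-[4-(benzyloxy)-3-methoxyphenyl](hydroxy)methyl}-5-(3,4-dimethoxyphenyl)-4-(hydroxymethyl)tetrahydrofuran-3-ol
Product: 18 (1S,3aS,4R,6aR)-4-[4-(benzyloxy)-3-methoxyphenyl]-1-(3,4-dimethoxyphenyl)dihydro-1H,3H-furo[3,4-c]furan-3a(4H)-ol, via primary tosylate 17 (not isolated)
Conditions: TsCl (1.2 equiv), pyridine, 0 °C; then 50 °C
Reagents that add atoms: none
Why: Selective sulfonylation of the primary C9'–OH, then intramolecular Williamson-type etherification (5-exo-tet) by the C7 hydroxyl; the C7–O bond is not broken, so C7 keeps its configuration, and attack by the tertiary C8–OH would give only a strained oxetane.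

Step 11
Reactants: 18 (1S,3aS,4R,6aR)-4-[4-(benzyloxy)-3-methoxyphenyl]-1-(3,4-dimethoxyphenyl)dihydro-1H,3H-furo[3,4-c]furan-3a(4H)-ol
Product: 19 (1S,3aS,4R,6aR)-1-(3,4-dimethoxyphenyl)-4-(4-hydroxy-3-methoxyphenyl)dihydro-1H,3H-furo[3,4-c]furan-3a(4H)-ol
Conditions: H2 (1 atm), 10% Pd/C, EtOAc, rt; stopped after one equivalent of H2
Reagents that add atoms: none
Why: Hydrogenolysis of an aryl benzyl ether; in neutral aprotic solvent the unhindered O-benzyl group should be cleaved well before the hindered, cyclic benzylic ethers at C7 and C7', and the reaction is stopped at that point.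

## Compound list

1 | 4-(benzyloxy)-3-methoxybenzaldehyde (O-benzylvanillin) | COc1cc(C=O)ccc1OCc1ccccc1 | starting material
2 | methyl propiolate | C#CC(=O)OC | starting material
3 | methyl (4R)-4-[4-(benzyloxy)-3-methoxyphenyl]-4-hydroxybut-2-ynoate | COC(=O)C#C[C@H](O)c1ccc(OCc2ccccc2)c(OC)c1 | intermediate
4 | methyl (4R)-4-[4-(benzyloxy)-3-methoxyphenyl]-4-[(triethylsilyl)oxy]but-2-ynoate | COC(=O)C#C[C@H](O[Si](CC)(CC)CC)c1ccc(OCc2ccccc2)c(OC)c1 | intermediate
5 | bis(pinacolato)diboron | CC1(C)OB(OC1(C)C)B1OC(C)(C)C(C)(C)O1 | starting material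
6 | methyl (2Z,4S)-4-[4-(benzyloxy)-3-methoxyphenyl]-3-(4,4,5,5-tetramethyl-1,3,2-dioxaborolan-2-yl)-4-[(triethylsilyl)oxy]but-2-enoate | COC(=O)/C=C(/B1OC(C)(C)C(C)(C)O1)[C@H](O[Si](CC)(CC)CC)c1ccc(OCc2ccccc2)c(OC)c1 | intermediate
7 | methyl (2Z,4S)-4-[4-(benzyloxy)-3-methoxyphenyl]-4-hydroxy-3-(4,4,5,5-tetramethyl-1,3,2-dioxaborolan-2-yl)but-2-enoate (not isolated) | COC(=O)/C=C(/B1OC(C)(C)C(C)(C)O1)[C@H](O)c1ccc(OCc2ccccc2)c(OC)c1 | intermediate
8 | (5S)-5-[4-(benzyloxy)-3-methoxyphenyl]-4-(4,4,5,5-tetramethyl-1,3,2-dioxaborolan-2-yl)furan-2(5H)-one | O=C1O[C@H](c2ccc(OCc3ccccc3)c(OC)c2)C(B2OC(C)(C)C(C)(C)O2)=C1 | intermediate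
9 | 3,4-dimethoxybenzaldehyde (veratraldehyde) | COc1ccc(C=O)cc1OC | starting material
10 | (trimethylsilyl)methanol | C[Si](C)(C)CO | starting material
11 | 4-{bis[(trimethylsilyl)methoxy]methyl}-1,2-dimethoxybenzene | COc1ccc(C(OC[Si](C)(C)C)OC[Si](C)(C)C)cc1OC | intermediate
12 | racemic chloro(3,4-dimethoxyphenyl)methyl (trimethylsilyl)methyl ether | COc1ccc(C(Cl)OC[Si](C)(C)C)cc1OC | intermediate
13 | (E)-(3,4-dimethoxybenzylidene)oxonio methanide, the carbonyl ylide (not isolated) | COc1ccc(/C=[O+]/[CH2-])cc1OC | intermediate
14 | (3S,3aR,6S,6aS)-3-[4-(benzyloxy)-3-methoxyphenyl]-6-(3,4-dimethoxyphenyl)-3a-(4,4,5,5-tetramethyl-1,3,2-dioxaborolan-2-yl)tetrahydro-1H,3H-furo[3,4-c]furan-1-one (cis-fused, boron cis to the C7 aryl group, veratryl exo) | COc1cc([C@H]2OC(=O)[C@@H]3[C@@H](c4ccc(OC)c(OC)c4)OC[C@]23B2OC(C)(C)C(C)(C)O2)ccc1OCc1ccccc1 | intermediate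
15 | (3R,3aS,6S,6aR)-3-[4-(benzyloxy)-3-methoxyphenyl]-6-(3,4-dimethoxyphenyl)-3a-hydroxytetrahydro-1H,3H-furo[3,4-c]furan-1-one | COc1cc([C@H]2OC(=O)[C@@H]3[C@@H](c4ccc(OC)c(OC)c4)OC[C@]23O)ccc1OCc1ccccc1 | intermediate
16 | (3S,4R,5S)-3-{(R)-[4-(benzyloxy)-3-methoxyphenyl](hydroxy)methyl}-5-(3,4-dimethoxyphenyl)-4-(hydroxymethyl)tetrahydrofuran-3-ol | COc1cc([C@@H](O)[C@@]2(O)CO[C@H](c3ccc(OC)c(OC)c3)[C@H]2CO)ccc1OCc1ccccc1 | intermediate
17 | [(2S,3R,4S)-4-{(R)-[4-(benzyloxy)-3-methoxyphenyl](hydroxy)methyl}-2-(3,4-dimethoxyphenyl)-4-hydroxytetrahydrofuran-3-yl]methyl 4-methylbenzenesulfonate (not isolated) | COc1cc([C@@H](O)[C@@]2(O)CO[C@H](c3ccc(OC)c(OC)c3)[C@H]2COS(=O)(=O)c2ccc(C)cc2)ccc1OCc1ccccc1 | intermediate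
18 | (1S,3aS,4R,6aR)-4-[4-(benzyloxy)-3-methoxyphenyl]-1-(3,4-dimethoxyphenyl)dihydro-1H,3H-furo[3,4-c]furan-3a(4H)-ol | COc1cc([C@H]2OC[C@@H]3[C@@H](c4ccc(OC)c(OC)c4)OC[C@]23O)ccc1OCc1ccccc1 | intermediate
19 | (1S,3aS,4R,6aR)-1-(3,4-dimethoxyphenyl)-4-(4-hydroxy-3-methoxyphenyl)dihydro-1H,3H-furo[3,4-c]furan-3a(4H)-ol (7R,8S,7'S,8'R in lignan numbering) | COc1cc([C@H]2OC[C@@H]3[C@@H](c4ccc(OC)c(OC)c4)OC[C@]23O)ccc1O | target

## Step count and least certain steps

Total step count: 11 (steps 1–4 to butenolide 8, steps 5–6 to chloro ether 12, steps 7–11 from their union to 19).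
Longest linear sequence: 9 steps (steps 1–4 and 7–11, from aldehyde 1).

**Step 7 (key step).**
What may go wrong:
- Loss of configuration at C7 through deprotonation of 8 by fluoride or by the ylide itself; the resulting 2-oxyfuran reprotonates without memory.
- Binding of fluoride to boron, followed by protodeboronation or loss of the electron-poor character of the alkene.
- Addition at the fully substituted C8 so slow that the ylide is lost by self-reaction or proton transfer.
- Insufficient exo over endo selectivity at C7'.
- Ionisation and hydrolysis of the very electron-rich chloro ether 12 before it meets fluoride.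

Fallback, using established reactions only: the roles of the two halves are exchanged, so that the lactone carbonyl sits on C9 and C8 becomes an enolisable α-carbon. The fallback sets out from 9, 2, 1 and 10 and returns at 18.
- Veratraldehyde 9 and methyl propiolate 2 give, under the conditions of step 1, methyl (4R)-4-(3,4-dimethoxyphenyl)-4-hydroxybut-2-ynoate F1.
- Semi-hydrogenation of F1 over lead-poisoned Pd/CaCO3 with quinoline and brief treatment with pyridinium tosylate give (5S)-5-(3,4-dimethoxyphenyl)furan-2(5H)-one F2.
- Aldehyde 1 and alcohol 10 give, as in step 5, 4-(benzyloxy)-3-methoxybenzaldehyde bis[(trimethylsilyl)methyl] acetal F3. Acetyl chloride, as in step 6, gives racemic [4-(benzyloxy)-3-methoxyphenyl]chloromethyl (trimethylsilyl)methyl ether F4.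
- F2 and F4 with CsF in MeCN give the cis-fused lactone (3S,3aR,6S,6aS)-6-[4-(benzyloxy)-3-methoxyphenyl]-3-(3,4-dimethoxyphenyl)tetrahydro-1H,3H-furo[3,4-c]furan-1-one F5. The dipolarophile is now a plain α,β-unsaturated lactone, a partner class for which this cycloaddition is established; the CH2 end of the ylide bonds to C8', and the ylide adds anti to the veratryl group.
- Deprotonation of F5 with LiN(SiMe3)2 at −78 °C and oxidation of the enolate with 2-(phenylsulfonyl)-3-phenyloxaziridine on the convex face give (3S,3aR,6R,6aR)-6-[4-(benzyloxy)-3-methoxyphenyl]-3-(3,4-dimethoxyphenyl)-6a-hydroxytetrahydro-1H,3H-furo[3,4-c]furan-1-one F6.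
- Reduction of F6 with iBu2AlH at −78 °C gives (3S,3aR,6R,6aR)-6-[4-(benzyloxy)-3-methoxyphenyl]-3-(3,4-dimethoxyphenyl)tetrahydro-1H,3H-furo[3,4-c]furan-1,6a-diol F7 (lactol, both anomers). Et3SiH with BF3·OEt2 at −78 °C removes the anomeric hydroxyl and gives 18.

The C7' proton of F2 is as acidic as the C7 proton of 8, so fluoride is dosed in the same way. What the fallback removes is the boron and the fully substituted alkene carbon.

**Step 1.**
What may go wrong: the electron-rich aldehyde adds slowly, so the uncatalysed addition of the alkynylzinc species can lower the enantiomeric purity of 3, and every later stereocentre inherits that purity.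

Fallback, from 1 and 2 back to 3: methyl propiolate 2 is deprotonated with LiN(SiMe3)2 at −78 °C and added to 1 to give racemic methyl 4-[4-(benzyloxy)-3-methoxyphenyl]-4-hydroxybut-2-ynoate F8. Kinetic resolution with Burkholderia cepacia lipase and vinyl acetate in tBuOMe should then acylate the S enantiomer, with the aryl group acting as the large substituent in the usual empirical model for lipases. This gives methyl (4S)-4-acetoxy-4-[4-(benzyloxy)-3-methoxyphenyl]but-2-ynoate F9 and leaves (R)-3, which is separated and taken into step 2.

**Step 8.**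
What may go wrong: the tertiary boronate is shielded on three sides and may be oxidised slowly. More strongly basic peroxide would open the lactone and could trigger retro-aldol cleavage of the C8–C8' bond in the β-hydroxy carbonyl product.

Fallback, from 14 to 18, bypassing 15–17: the oxidation is moved to the end, where no base-sensitive group is left.
- Lactone 14 is reduced with iBu2AlH at −78 °C to (3S,3aR,6S,6aS)-3-[4-(benzyloxy)-3-methoxyphenyl]-6-(3,4-dimethoxyphenyl)-3a-(4,4,5,5-tetramethyl-1,3,2-dioxaborolan-2-yl)tetrahydro-1H,3H-furo[3,4-c]furan-1-ol F10 (lactol, both anomers).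
- Et3SiH with BF3·OEt2 at −78 °C gives (1S,3aR,4S,6aR)-4-[4-(benzyloxy)-3-methoxyphenyl]-1-(3,4-dimethoxyphenyl)-3a-(4,4,5,5-tetramethyl-1,3,2-dioxaborolan-2-yl)tetrahydro-1H,3H-furo[3,4-c]furan F11.
- H2O2 and NaOH in THF/H2O then oxidise the C–B bond with retention to give 18.

**Step 10.**
What may go wrong: sulfonylation of the benzylic C7 hydroxyl in competition with the primary one, followed by ionisation at C7 and loss of its configuration; displacement of the tosylate by chloride; closure to the oxetane by the tertiary hydroxyl.

Fallback, from 15 to 18, without opening ring A: lactone 15 is reduced with iBu2AlH (3 equiv, −78 °C) to (3R,3aS,6S,6aR)-3-[4-(benzyloxy)-3-methoxyphenyl]-6-(3,4-dimethoxyphenyl)tetrahydro-1H,3H-furo[3,4-c]furan-1,3a-diol F12 (lactol, both anomers). The anomeric hydroxyl is then removed with Et3SiH and BF3·OEt2 at −78 °C through the cyclic oxocarbenium ion, which gives 18.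

## Further compounds

F1 | step 7 | methyl (4R)-4-(3,4-dimethoxyphenyl)-4-hydroxybut-2-ynoate | COC(=O)C#C[C@H](O)c1ccc(OC)c(OC)c1
F2 | step 7 | (5S)-5-(3,4-dimethoxyphenyl)furan-2(5H)-one | O=C1O[C@H](c2ccc(OC)c(OC)c2)C=C1
F3 | step 7 | 4-(benzyloxy)-3-methoxybenzaldehyde bis[(trimethylsilyl)methyl] acetal | COc1cc(C(OC[Si](C)(C)C)OC[Si](C)(C)C)ccc1OCc1ccccc1
F4 | step 7 | racemic [4-(benzyloxy)-3-methoxyphenyl]chloromethyl (trimethylsilyl)methyl ether | COc1cc(C(Cl)OC[Si](C)(C)C)ccc1OCc1ccccc1
F5 | step 7 | (3S,3aR,6S,6aS)-6-[4-(benzyloxy)-3-methoxyphenyl]-3-(3,4-dimethoxyphenyl)tetrahydro-1H,3H-furo[3,4-c]furan-1-one | COc1cc([C@H]2OC[C@@H]3[C@@H](c4ccc(OC)c(OC)c4)OC(=O)[C@H]23)ccc1OCc1ccccc1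
F6 | step 7 | (3S,3aR,6R,6aR)-6-[4-(benzyloxy)-3-methoxyphenyl]-3-(3,4-dimethoxyphenyl)-6a-hydroxytetrahydro-1H,3H-furo[3,4-c]furan-1-one | COc1cc([C@H]2OC[C@@H]3[C@@H](c4ccc(OC)c(OC)c4)OC(=O)[C@]23O)ccc1OCc1ccccc1
F7 | step 7 | (3S,3aR,6R,6aR)-6-[4-(benzyloxy)-3-methoxyphenyl]-3-(3,4-dimethoxyphenyl)tetrahydro-1H,3H-furo[3,4-c]furan-1,6a-diol (lactol, both anomers) | COc1cc([C@H]2OC[C@@H]3[C@@H](c4ccc(OC)c(OC)c4)OC(O)[C@]23O)ccc1OCc1ccccc1
F8 | step 1 | racemic methyl 4-[4-(benzyloxy)-3-methoxyphenyl]-4-hydroxybut-2-ynoate | COC(=O)C#CC(O)c1ccc(OCc2ccccc2)c(OC)c1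
F9 | step 1 | methyl (4S)-4-acetoxy-4-[4-(benzyloxy)-3-methoxyphenyl]but-2-ynoate | COC(=O)C#C[C@@H](OC(C)=O)c1ccc(OCc2ccccc2)c(OC)c1
F10 | step 8 | (3S,3aR,6S,6aS)-3-[4-(benzyloxy)-3-methoxyphenyl]-6-(3,4-dimethoxyphenyl)-3a-(4,4,5,5-tetramethyl-1,3,2-dioxaborolan-2-yl)tetrahydro-1H,3H-furo[3,4-c]furan-1-ol (lactol, both anomers) | COc1cc([C@H]2OC(O)[C@@H]3[C@@H](c4ccc(OC)c(OC)c4)OC[C@]23B2OC(C)(C)C(C)(C)O2)ccc1OCc1ccccc1
F11 | step 8 | (1S,3aR,4S,6aR)-4-[4-(benzyloxy)-3-methoxyphenyl]-1-(3,4-dimethoxyphenyl)-3a-(4,4,5,5-tetramethyl-1,3,2-dioxaborolan-2-yl)tetrahydro-1H,3H-furo[3,4-c]furan | COc1cc([C@H]2OC[C@@H]3[C@@H](c4ccc(OC)c(OC)c4)OC[C@]23B2OC(C)(C)C(C)(C)O2)ccc1OCc1ccccc1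
F12 | step 10 | (3R,3aS,6S,6aR)-3-[4-(benzyloxy)-3-methoxyphenyl]-6-(3,4-dimethoxyphenyl)tetrahydro-1H,3H-furo[3,4-c]furan-1,3a-diol (lactol, both anomers) | COc1cc([C@H]2OC(O)[C@@H]3[C@@H](c4ccc(OC)c(OC)c4)OC[C@]23O)ccc1OCc1ccccc1
A1 | alternative 1 | cis-fused 3-oxabicyclo[3.2.0]heptan-6-one with tert-butyldimethylsilyloxy on C8, exo 4-(tert-butyldimethylsilyloxy)-3-methoxyphenyl on C7 and veratryl on C7' (configuration at C7, C8, C7', C8' as in 19) | COc1cc([C@H]2C(=O)[C@@H]3[C@@H](c4ccc(OC)c(OC)c4)OC[C@]23O[Si](C)(C)C(C)(C)C)ccc1O[Si](C)(C)C(C)(C)C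
A2 | alternative 1 | tert-butyl{[(5S)-5-(3,4-dimethoxyphenyl)-2,5-dihydrofuran-3-yl]oxy}dimethylsilane | COc1ccc([C@H]2OCC(O[Si](C)(C)C(C)(C)C)=C2)cc1OC
A3 | alternative 1 | [4-(tert-butyldimethylsilyloxy)-3-methoxyphenyl]ketene | COc1cc(C=C=O)ccc1O[Si](C)(C)C(C)(C)C
A4 | alternative 1 | cis-fused furofuranone with tert-butyldimethylsilyloxy on C8 and a silylated guaiacyl group on C7 (silyl ether counterpart of 15) | COc1cc([C@H]2OC(=O)[C@@H]3[C@@H](c4ccc(OC)c(OC)c4)OC[C@]23O[Si](C)(C)C(C)(C)C)ccc1O[Si](C)(C)C(C)(C)C
A5 | alternative 2 | (2R,3S,4Z)-2-{4-[(tert-butyldimethylsilyl)oxy]-3-methoxyphenyl}-3-{[(tert-butyldimethylsilyl)oxy]methyl}-4-(3,4-dimethoxybenzylidene)tetrahydrofuran-3-ol | COc1cc([C@H]2OC/C(=C/c3ccc(OC)c(OC)c3)[C@]2(O)CO[Si](C)(C)C(C)(C)C)ccc1O[Si](C)(C)C(C)(C)C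
A6 | alternative 2 | (3R)-1-[(tert-butyldimethylsilyl)oxy]-3-{4-[(tert-butyldimethylsilyl)oxy]-3-methoxyphenyl}-3-(prop-2-yn-1-yloxy)propan-2-one | COc1cc([C@@H](OCC#C)C(=O)CO[Si](C)(C)C(C)(C)C)ccc1O[Si](C)(C)C(C)(C)C
A7 | alternative 2 | (3,4-dimethoxyphenyl)boronic acid | COc1ccc(B(O)O)cc1OC
A8 | alternative 3 | [(3S,4R,5S)-4-{[(tert-butyldimethylsilyl)oxy]methyl}-5-(3,4-dimethoxyphenyl)-3-hydroxytetrahydrofuran-3-yl][4-(benzyloxy)-3-methoxyphenyl]methanone | O=C(c1ccc(OCc2ccccc2)c(OC)c1)[C@@]1(O)CO[C@H](c2ccc(OC)c(OC)c2)[C@H]1CO[Si](C)(C)C(C)(C)C
A9 | alternative 3 | (5R,6S)-4-[4-(benzyloxy)-3-methoxyphenyl]-5-{[(tert-butyldimethylsilyl)oxy]methyl}-6-(3,4-dimethoxyphenyl)-4-hydroxytetrahydro-2H-pyran-3(4H)-one (either configuration at C4, which is lost in the shift) | O=C1CO[C@H](c2ccc(OC)c(OC)c2)[C@@H](CO[Si](C)(C)C(C)(C)C)C1(O)c1ccc(OCc2ccccc2)c(OC)c1
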